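The earlier runs and the new flask were generated by integration with made-up constants; noise was put on by code.

**Early slowness.** Saturday's run turns slow early, and its substrate does not account for that: the rate is 21.4 mM h⁻¹ up to the first reading and 3.32 mM h⁻¹ between the last two. That rate ratio of 6.45 is larger than the ratio of 2.57 in mean [substrate] over the same two intervals.

| flask | substrate | coupling partner | free catalyst | time |
|---|---|---|---|---|
| Saturday's | 120 mM | 300 mM | 9.60 mM |  |
| Thursday's | 180 mM | 300 mM | 9.60 mM |  |
| Sunday's | 120 mM | 300 mM | 9.60 mM | 44 h |

- Saturday's run (time / h: [substrate] / mM): 0.44: 110.6; 0.70: 104.7; 1.1: 99.0; 1.7: 88.5; 2.8: 75.6; 4.4: 62.9; 6.9: 51.7; 11: 38.1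
- Thursday's run (time / h: [substrate] / mM): 0.44: 167.4; 0.70: 159.7; 1.1: 150.5; 1.7: 141.0; 2.8: 124.2; 4.4: 109.5; 6.9: 94.4; 11: 81.2

(readings scatter by 0.6 mM)

- Overall: substrate + coupling partner -> target, with free catalyst as catalyst.
- Constant volume, constant temperature.
- What is held in complexes is read along with the free species.
- "The second partner" is coupling partner.
- An order is taken over about fifteen percent of the charge, up and down.

- reaction order in [substrate] at the outset, round the charge of the Saturday's run, defined at two percent of the substrate turned into target (one fixed amount of target, the same in the runs compared)
- substrate in the Sunday's run at 44 h, as a share of the substrate charged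

**The order.** Saturday's and Thursday's runs share their charges of coupling partner and free catalyst, so I compare their drops up to the first reading and get an order of 0.715. My doubt is that Thursday's run has made more target by then, which I can correct once the slowing is measured.

**The ceiling.** I call activity the rate divided by [substrate] raised to that order. Between the early and late intervals it falls to 0.305 of its early value in Saturday's run and to 0.183 in Thursday's. A straight line against target reaches zero at 106 mM and 111 mM respectively. Their mean, 109 mM, is my ceiling, the amount of target at which activity reaches zero, taken as one value for both substrate charges at the coupling partner and free catalyst charges these runs share.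

**Two objections.** Two points make any line straight, but the line and order predict 11.4 mM h⁻¹ for Saturday's middle interval, and the readings give 11.7 mM h⁻¹. Correcting the order for the unequal target moves it to 0.753.

**The tail.** Sunday's charge matches Saturday's, so I estimate its substrate floor at 11.3 mM. I treat the gap above that floor as a pseudo-first-order decay, with a constant of 0.0987 h⁻¹ late in Saturday's run, scaled to 0.0644 h⁻¹ at the mean substrate still ahead. From Saturday's last reading I estimate 14.5 mM in Sunday's run at 44 h, or 12.1% of the charge.

**The forecast.** It gives an order of 0.7 and 11%, suspecting “catalyst lost per turnover, or strong target poisoning”.

**The result.** The flask gives an order of 0.78 and 12.5% of the substrate in Sunday's run.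

    free catalyst + substrate ⇌ catalyst-substrate complex, settled at all times (1.520 M⁻¹)
    catalyst-substrate complex + coupling partner ⇌ ternary complex, settled at all times (2.430 M⁻¹)
    ternary complex → target + free catalyst (25.67 h⁻¹)
    free catalyst + substrate → spent catalyst + substrate (1.933 M⁻¹ h⁻¹)

**Near the ceiling.** Sunday's run has made 105 mM of target at 44 h, which is 96.6% of my ceiling. Without the conversion of free catalyst into spent catalyst, that run keeps 0.0640% of its substrate at that time rather than 12.5%, so this loss is the reason for the substrate still there. Making target equal to half of its charge takes Thursday's run to 82.8% of the ceiling, against 55.2% for Saturday's run, and Thursday's run needs 8.10 h for it against 4.94 h.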